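A ratio of 0.363, read off scattered readings, opens the books: it is the fractional rate of loss of electrophile in the winter run between 30.0 min and 50.0 min, set against the same rate up to 12.0 min.

| flask | electrophile | nucleophile | free base | temperature | remark | time |
|---|---|---|---|---|---|---|
| winter | 0.050 M | 1.1 equiv | 1.7 equiv (fed, over 2.5 h) | 5 °C | run made earlier |  |
| alpha | 0.050 M | 1.10 equiv | 1.10 equiv (fed, over 2.5 h) | 5 °C |  | 2.5 h |
| eta | 0.050 M | 1.10 equiv | 1.10 equiv | 5 °C | everything together at the start | 1.5 h |

- winter (time / min: product / %, electrophile / %): 12.0: 26.0, 74.4; 25.0: 38.6, 59.9; 30.0: 42.2, 56.7; 50.0: 54.1, 47.4

(readings scatter by 0.5 percentage points)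

- for acid set free the idle adduct is counted in
- on the list of suspects stand: electrophile + nucleophile -> acid set free + product; nucleophile + acid set free <-> protonated nucleophile; acid set free + free base <-> salt of the base; acid set free + free base <-> idle adduct; free base <-> dormant form
- no earlier run changes the charge of free base; that part of a forecast is a guess

- which of the two ends with the higher amount of product, in percent of the electrophile charged ("neither" if they lie within 2 percentage points) (alpha / eta / neither)
- product at the end, in percent of the electrophile charged, alpha
- product at the end, in percent of the electrophile charged, eta

By charge the electrophile is the limiting reagent, so we keep its ledger in fractions of its charge. On the list of suspects, each part lost becomes product and sets free one part of acid, which can pair with free base or with nucleophile. We count nucleophile paired in this way as not working.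

If the rate goes as electrophile times free nucleophile, the ratio compares free nucleophile in the two stretches. For the early stretch we neglect acid and take the nucleophile charge less half the first product reading, 97.0% of the electrophile charge. This gives a rate constant, in charge units, of 0.0254 min⁻¹. Late on, our estimate of free nucleophile is then 35.3%, while the nucleophile charge less the mean product would leave 61.9%. The gap, 26.6% of the electrophile charge, is our parked nucleophile, the protonated nucleophile entered as a fixed sum.

Working nucleophile is therefore 83.4%, less than the electrophile charge. Integrating the second-order law with it gives 70.2% product for alpha and 61.3% for eta. In this reckoning alpha's books then close with 13.2% free nucleophile. We commit to alpha, since this reckoning separates the two flasks by time and alpha's time is longer. The feed of free base is not in it, and the winter allowance is carried across a changed base charge and, for eta, a changed way of adding the base, which is a guess.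

The forecast differs, with 74% for alpha, 72% for eta and neither as its verdict, adding “The uncertainty is large because the base charge is extrapolated.”

The flask gives 73.6% for alpha and 69.0% for eta, so alpha ends higher, by 4.6 percentage points. With eta's time, alpha stands at 63.3%, less than eta.

    electrophile + nucleophile → acid set free + product (k = 0.616 M⁻¹ min⁻¹, Ea = 54.0 kJ mol⁻¹)
    nucleophile + acid set free ⇌ protonated nucleophile, settled at all times (K = 4290 M⁻¹, ΔH = −1.00 kJ mol⁻¹)
    acid set free + free base ⇌ salt of the base, settled at all times (K = 3700 M⁻¹, ΔH = −28.0 kJ mol⁻¹)
    acid set free + free base ⇌ idle adduct, settled at all times (K = 69.4 M⁻¹, ΔH = −16.0 kJ mol⁻¹)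
    free base ⇌ dormant form (K = 0.896, k = 0.00153 min⁻¹, Ea = 97.0 kJ mol⁻¹, ΔH = 22.0 kJ mol⁻¹)
    (constants at 5 °C)

Our parked sum on alpha's product leaves 9.80% of the electrophile charge as free nucleophile, and the flask holds 16.7%. On eta read at 40 min, with 53.0% product, the same sum leaves 30.4%, and that flask holds 37.3%.

The earlier runs and the new flask were generated by integration with constants of no real substance, noise included.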